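Set two amounts side by side before you think of any speed: the nucleophile charged and the electrophile charged.

| flask | electrophile | nucleophile | free base | remark | time |
|---|---|---|---|---|---|
| autumn | 0.050 M | 0.015 M | 0.060 M | run made earlier |  |
| midnight | 0.050 M | 0.034 M | 0.060 M | run made earlier |  |
| noon | 0.050 M | 0.066 M | 0.060 M | run made earlier |  |
| dusk | 0.094 M | 0.055 M | 0.060 M | run made earlier |  |
| east | 0.050 M | 0.0550 M | 0.0600 M |  | 2.5 min |
| north-east | 0.15 M | 0.0200 M | 0.0600 M |  | 1.2 min |

| run | time / s | product / % | electrophile / % |
|---|---|---|---|
| autumn | 10.0 | 18.1 | 81.9 |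
| autumn | 25.0 | 26.6 | 73.5 |
| autumn | 50.0 | 28.8 | 70.3 |
| autumn | 80.0 | 26.8 | 71.4 |
| midnight | 20.0 | 48.7 | 53.7 |
| midnight | 40.0 | 58.1 | 43.7 |
| midnight | 60.0 | 62.6 | 37.2 |
| midnight | 80.0 | 63.9 | 34.8 |
| noon | 10.0 | 59.0 | 42.6 |
| noon | 25.0 | 76.4 | 21.6 |
| noon | 50.0 | 88.2 | 9.5 |
| noon | 80.0 | 94.3 | 4.5 |
| dusk | 10.0 | 36.3 | 63.4 |
| dusk | 25.0 | 48.6 | 52.7 |
| dusk | 50.0 | 52.7 | 46.0 |
| dusk | 80.0 | 57.1 | 42.3 |

(readings scatter by 1 percentage point)

- steps under discussion: electrophile + nucleophile -> acid set free + product; nucleophile + acid set free <-> protonated nucleophile; acid set free + free base <-> salt of the base; nucleophile <-> dormant form; 2 nucleophile -> homo dimer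

* the flask that ends with the higher amount of product, in percent of the electrophile charged, or "neither" when 2 percentage points or less lies between them (east / north-east / neither)
* final product, as a percentage of the electrophile charged, in east
* final product, as a percentage of the electrophile charged, in north-east

Each turn of the main step uses one nucleophile and one electrophile. So in north-east, the nucleophile charged divided by the electrophile charged gives 13.3%. Call this ratio the cap: the product, in percent of the electrophile charged, that the nucleophile can pay for. The nucleophile is the limiting reagent there. In east the same ratio is 110%, higher than in north-east, and since the nucleophile charged there is more than the electrophile charged, the electrophile is the limiting reagent in east.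

Why these two amounts? In north-east the free base, at 0.0600 M, exceeds the 0.0200 M of acid that the nucleophile can set free. As for time, the midnight run read 62.6% at 60.0 s and 63.9% at 80.0 s, and north-east runs 1.2 min, longer than the first of these.

Now ask how near a flask comes to its cap. Dusk, also short of nucleophile, has a cap of 58.5% and read 57.1% at 80.0 s, a reach of 97.6%, which carries the scatter of that reading. Your own reckoning for north-east is then 13.0%. For east, take noon as the guide: its ratio is 132%, and it read 94.3% at 80.0 s, still climbing. So you commit to east.

The forecast says east, with 92% for east and 12.8% for north-east, the second just under your figure: “north-east is capped by its nucleophile”.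

The flasks give 94.3% in east and 13.2% in north-east, so east ends higher, and the forecast held.

    electrophile + nucleophile → acid set free + product (k = 3.06 L mol⁻¹ s⁻¹)
    nucleophile + acid set free ⇌ protonated nucleophile, settled at all times (K = 860 L mol⁻¹)
    acid set free + free base ⇌ salt of the base (K = 7400 L mol⁻¹, k = 25.1 L mol⁻¹ s⁻¹)
    nucleophile ⇌ dormant form (K = 0.256, k = 0.00467 s⁻¹)
    2 nucleophile → homo dimer (k = 0.153 L mol⁻¹ s⁻¹)

In north-east, 13.2% stands beside the cap of 13.3%; 0.015% of the nucleophile is left at 1.20 min, while 86.8% of the electrophile stays. The main reason is the consumption of nucleophile: in the run where it is not consumed, north-east reaches 98.8% instead of 13.2%. Charge a neighbour of north-east with 0.034 M of nucleophile and the cap becomes 22.7%; that flask gives 22.4%.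

The earlier runs and the new flask are simulated from invented constants; noise was put on by code.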